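1. D is what I am paid in, so I keep the books in points of the J charged, and every point must stand under some entry. The flasks, readings and questions are these:

| setting | alder | elm | flask |
|---|---|---|---|
| J | 0.66 M | 0.66 M | 0.66 M |
| L | 0.627 M | 0.627 M | 0.627 M |
| Z | 0.132 M | 0.132 M | 0.132 M |
| temperature | 5 °C | −10 °C | 5 °C |
| remark | the very flask that is asked about, followed so far | run made earlier |  |
| time |  |  | 8.0 d |

| run | time / d | D / % | J / % |
|---|---|---|---|
| alder | 0.833 | 49.7 | 32.9 |
| alder | 1.67 | 58.6 | 19.6 |
| alder | 2.50 | 62.1 | 13.2 |
| alder | 3.00 | 62.9 | 10.7 |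
| alder | 4.00 | 64.8 | 8.0 |
| alder | 5.00 | 65.6 | 6.0 |
| elm | 1.67 | 36.7 | 51.0 |
| elm | 4.00 | 52.7 | 29.4 |
| elm | 5.00 | 56.0 | 25.3 |
| elm | 6.00 | 58.7 | 21.7 |
| elm | 8.00 | 62.5 | 16.7 |
| elm | 10.0 | 63.7 | 13.5 |

(readings scatter by 0.3 percentage points)

- delta: change nothing and wait 4.0 d more
- alpha: at 8.0 d add L, 50.0% of the amount charged, then wait 4.0 d
- eta: at 8.0 d take out 90% of the D then present, then wait 4.0 d
- theta: at 8.0 d raise the temperature by 15 K, then wait 4.0 d

- what is taken out of D is counted as made
- additions bring no volume worth counting

* D, in percent of the J first charged, at 8.0 d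
* the option that brings most further D ("none" if no option brings more than 2 percentage points) (delta / alpha / eta / theta / none)
* D present, with what was taken out counted in, in percent of the J first charged, after delta
* D present, with what was taken out counted in, in percent of the J first charged, after alpha

2. I close the books on the alder run at its last reading, 5.00 d. D holds 65.6% and free J holds 6.0%, so 28.4% is missing.

3. Z is the next entry. If one Z takes at most one J, the Z charge covers at most 20.0% of J, which is less than the missing amount.

4. What stays open is 8.40%. I call this the unpaid balance: the points of J charged, minus D, minus free J, minus the whole Z charge counted in J. As long as one Z takes at most one J, it is a floor for the J gone by some other way; it is also a reading, with scatter 0.3 percentage points on each of its two readings. At 3.00 d it stood at 6.40%, so it grows as the alder run goes on.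

5. Free J in the alder run falls by 0.125 of a power of ten between 4.00 d and 5.00 d. Holding that pace, I put it near 2.53% at 8.0 d.

6. An option that merely finishes J draws on that amount, and the balance read at 5.00 d is larger than it. If the balance is a form that D enters and can leave, taking D out could bring about 10.9%. The readings do not prove that return, but I commit to eta.

7. The forecast gives 67.1% at 8.0 d, 67.9% after delta and 69.4% after alpha, and it picks alpha, holding that “Only about 3.5 points of J remain, which caps every option”. Our picks differ.

The flask gives 67.9% at 8.0 d, and eta brings 12 points, against 8.5 points for theta, 2.2 points for alpha and 1.1 points for delta; D stands at 69.0% after delta and 70.1% after alpha. The scheme is: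

    Z + L → X (k = 0.0324 M⁻¹ h⁻¹, Ea = 77.0 kJ mol⁻¹)
    J + Z → Q (k = 0.223 M⁻¹ h⁻¹, Ea = 58.0 kJ mol⁻¹)
    D ⇌ G (K = 0.209, k = 0.00784 h⁻¹, Ea = 103 kJ mol⁻¹, ΔH = −32.0 kJ mol⁻¹)
    J + L → D (k = 0.118 M⁻¹ h⁻¹, Ea = 60.0 kJ mol⁻¹)
    Z ⇌ E (K = 3.80, k = 0.0185 h⁻¹, Ea = 99.0 kJ mol⁻¹, ΔH = −61.0 kJ mol⁻¹)
    (constants at 5 °C)

At 8.00 d the flask holds 14.0% as G, the form D turns into and returns from. The unpaid balance there is 9.20%, and with the 2.92% of free J it makes 12.1%. In the flask charged with 1.7 M of J, D reaches 30.3% at 8.00 d and free J stands at 56.1%, so the balance is 5.85%, and G there holds 6.32%.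

(Readings and results were generated by integration with made-up constants; scatter was added.)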